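I wanted to know which set-up sends the largest share of captured intermediate to target.

| flask | substrate | first nucleophile | second nucleophile | remark | time |
|---|---|---|---|---|---|
| Sunday's | 23 mM | 92 mM | 23 mM | run made earlier |  |
| Thursday's | 32 mM | 92 mM | 23 mM | run made earlier |  |
| Wednesday's | 51 mM | 92 mM | 23 mM | run made earlier |  |
| Friday's | 23 mM | 46 mM | 23 mM | run made earlier |  |
| alder | 23 mM | 92.0 mM | 23.0 mM | one stirred flow tank at steady state, fed with the mixture as stated, mean residence time 50.0 min |  |
| larch | 23 mM | 92.0 mM | 23.0 mM | one stirred flow tank at steady state, fed with the mixture as stated, mean residence time 10 min |  |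
| birch | 23 mM | 92.0 mM | 23.0 mM | everything together in a closed stirred flask, run for 10 min | 10 min |
| cedar | 23 mM (fed, over 8.00 min) | 92.0 mM | 23.0 mM | a stirred flask in which substrate is dosed at a steady rate over 8.00 min without added volume, worked up at 10 min | 10 min |

| run | time / min | target / % | other capture product / % |
|---|---|---|---|
| Sunday's | 1.50 | 14.3 | 8.0 |
| Sunday's | 3.00 | 26.2 | 14.0 |
| Sunday's | 5.00 | 37.8 | 18.2 |
| Sunday's | 6.00 | 44.2 | 20.1 |
| Thursday's | 0.833 | 8.2 | 4.3 |
| Thursday's | 2.00 | 18.7 | 9.4 |
| Thursday's | 4.00 | 33.0 | 16.1 |
| Thursday's | 6.00 | 43.6 | 19.8 |
| Wednesday's | 0.833 | 8.4 | 5.4 |
| Wednesday's | 2.00 | 19.3 | 8.8 |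
| Wednesday's | 4.00 | 34.3 | 15.6 |
| Wednesday's | 6.00 | 45.9 | 17.7 |
| Friday's | 0.500 | 3.4 | 4.3 |
| Friday's | 1.00 | 7.2 | 8.9 |
| Friday's | 2.50 | 17.4 | 17.6 |
| Friday's | 6.00 | 34.8 | 29.2 |

(each reading ± 0.5 percentage points)

- the stated concentrations are those of everything mixed, before any reaction; amounts are the same in each set-up
- the numbers in the tables scatter by 0.5 percentage points (one standard deviation)
- what may be going on: substrate -> intermediate; first nucleophile + intermediate -> target; second nucleophile + intermediate -> other capture product; second nucleophile -> decomposed reagent; first nucleophile <-> dormant form; second nucleophile -> decomposition product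
- the feed brings no volume worth counting
- the earlier runs were made in a closed, stirred flask

* the set-up with the highest share of target in all that became target or other capture product, at the outlet or at the end ("none" if the first two lie within 2 percentage points) (alder / larch / birch / cedar / none)
* share of target in all that became target or other capture product, at the outlet or at the end, alder
* share of target in all that became target or other capture product, at the outlet or at the end, larch
* share of target in all that became target or other capture product, at the outlet or at the end, birch
* share of target in all that became target or other capture product, at the outlet or at the end, cedar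

At 6.00 min, target plus other capture product stood at 64.3%, 63.4% and 63.6% of the charge in Sunday's, Thursday's and Wednesday's runs, although the substrate rose from 23 mM to 51 mM. So I took release of the intermediate as a first-order, rate-limiting step, with 0.172 min⁻¹. The nucleophiles then divide the intermediate. From Friday's two earliest readings I read the selectivity factor 0.402, the target formed per other capture product at equal amounts of the two nucleophiles. Multiplied by first nucleophile over second nucleophile, it gives the capture ratio, and the share is that ratio over one plus itself.

At the feed, 4.00 charges against 1.00 gave a ratio of 1.61, a share of 61.7%. But between 3.00 min and 6.00 min Sunday's run made the two products in the ratio 2.95, more than the 1.77 that consumption leaves at mid-window. So I read a decay of second nucleophile, 0.114 min⁻¹, a reading that carries the scatter of a small difference and lumps in any change in first nucleophile.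

The alder tank has one composition, so its share is the local one. With 0.896 of the charge released, my first pass, sending that release to target, left 3.10 charges of first nucleophile and 0.149 of second, a ratio of 8.36. But that pass charged second nucleophile nothing for capture. Putting back the 0.0957 of other capture product, and target at 0.800, gave a ratio of 9.53, a share of 90.5%.

The forecast chose alder, at 88.3% (84.5% to 91%), with larch 75.8%, birch 71.2% and cedar 74.1%, because the “long residence time lets the second nucleophile die”. My figure lies above its 88.3%, inside its range.

The set-up alder stood first at 88.8%, ahead of cedar at 76.9%, larch at 75.8% and birch at 72.0%; the forecast's choice fails if that lead of 12 percentage points falls under 2 points.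

substrate → intermediate (k = 0.169 min⁻¹); first nucleophile + intermediate → target (k = 2050 L mol⁻¹ min⁻¹); second nucleophile + intermediate → other capture product (k = 5070 L mol⁻¹ min⁻¹); second nucleophile → decomposed reagent (k = 0.157 min⁻¹); first nucleophile ⇌ dormant form (K = 0.740, k = 0.0770 min⁻¹); second nucleophile → decomposition product (k = 5.57 × 10⁻⁴ min⁻¹) First nucleophile in the alder tank stood at 45.5 mM, half of its feed. The alder share means a capture ratio of 7.90, so at my selectivity factor of 0.402 I reckoned that the alder tank held 0.101 of a charge of second nucleophile. For the larch tank, with 58.8 mM of first nucleophile and a share of 75.8%, the same reckoning gave 0.327 of a charge of second nucleophile.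

The earlier runs and the new flask stem from a simulated flask for substances that don't exist.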